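The route rests on disconnecting the bond between the quaternary carbon of the 3(2H)-furanone (C-2 of that ring, bearing the methyl group) and the exocyclic methine carbon of the γ-ylidene butenolide. Forming this bond last closes the nine-membered oxacycle that holds the furanone oxygen, the CH(Me)–CH2–CH(O-acyl) chain and the butenolide β- and γ-carbons. The key step is an intramolecular vinylogous addition–elimination: a planar, aromatic furan-3-olate attacks the δ-carbon of an enol tosylate of the butenolide and tosylate leaves. The furanone α-carbon is stereolabile and the enol tosylate geometry is lost in the adduct, so four precursor stereoisomers converge on one product. The precursor is an open chain carrying both five-membered rings.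

Key step: step 16

Remark on numbering (germacrane-type, used below): C1 = O-bearing sp2 carbon of the furanone; C2 = furanone CH; C3 = furanone C=O; C4 = quaternary furanone carbon with CH3; C5 = exocyclic methine; C6, C7, C11, C12 = γ-, β-, α- and carbonyl carbons of the butenolide; C8 = CH–O(ester); C9 = CH2; C10 = CH(CH3); C13 = CH2OH on C11.

Assumption: the enol tosylate is carried as an E/Z mixture at C5=C6 and, from step 13 on, C4 (in 25 also C1) as a mixture of epimers, so the SMILES of these compounds carry no descriptor there. The sense of induction in step 7 is assigned by analogy with aromatic and α-substituted unsaturated aldehydes; the mirror-image ligand would be used if the sense were opposite.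

Step 1
Reactants: 1 but-2-yne-1,4-diol; 2 vinylmagnesium chloride
Product: 5 4-ethenyl-3-(hydroxymethyl)furan-2(5H)-one, via chelated alkenylmagnesium alkoxide 3 (not isolated), via Z-hydroxy acid 4 (not isolated)
Conditions: 2 (4 equiv), THF, reflux; CO2 (g), 0 °C; 2 M HCl
Reagents that add atoms: carbon dioxide (O=C=O)
Why: Hydroxyl-directed anti-carbomagnesiation of the propargylic diol places magnesium on C11 cis to the C6 alkoxide, and carboxylation followed by acid-induced lactonisation of the Z-hydroxy acid should close the butenolide with C13 in place; no stereocentre is involved.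

Step 2
Reactants: 5 4-ethenyl-3-(hydroxymethyl)furan-2(5H)-one
Product: 6 3-[(tert-butyldimethylsilyloxy)methyl]-4-ethenylfuran-2(5H)-one
Conditions: TBSCl, imidazole, DMF, 0 °C → rt
Reagents that add atoms: tert-butyldimethylsilyl chloride (C[Si](C)(Cl)C(C)(C)C)
Why: Standard silylation of the primary allylic alcohol; the lactone is inert to imidazole.

Step 3
Reactants: 6 3-[(tert-butyldimethylsilyloxy)methyl]-4-ethenylfuran-2(5H)-one
Product: 8 [3-ethenyl-4-(tert-butyldimethylsilyloxymethyl)-5-oxofuran-2(5H)-ylidene]methyl 4-methylbenzenesulfonate (E/Z mixture), via lithium formyl enolate 7 (not isolated)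
Conditions: LiHMDS (2.2 equiv), THF, −78 °C; HCO2Et, −78 → −20 °C; TsCl, −78 → 0 °C
Reagents that add atoms: ethyl formate (CCOC=O); 4-methylbenzenesulfonyl chloride (Cc1ccc(cc1)S(=O)(=O)Cl)
Why: γ-Deprotonation gives the aromatic furan-2-olate, a Claisen-type formylation under thermodynamic control should stop at the stabilised enolate 7 (the α-carbon is blocked, so only the γ-formyl product can be deprotonated), and sulfonylation of the exocyclic enolate oxygen gives the vinylogous mixed anhydride 8, whose alkene geometry is irrelevant for step 16.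

Step 4
Reactants: 8 the enol tosylate of step 3
Product: 9 [3-formyl-4-(tert-butyldimethylsilyloxymethyl)-5-oxofuran-2(5H)-ylidene]methyl 4-methylbenzenesulfonate (E/Z mixture)
Conditions: OsO4 (2 mol%), NaIO4, 2,6-lutidine, dioxane/H2O, rt
Reagents that add atoms: osmium tetroxide (O=[Os](=O)(=O)=O); sodium periodate ([Na+].[O-][I](=O)(=O)=O)
Why: Lemieux–Johnson cleavage should attack the monosubstituted vinyl group in preference to the tetrasubstituted ester-conjugated C7=C11 bond and the electron-poor trisubstituted enol sulfonate alkene.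

Step 5
Reactants: 10 (R)-3-bromo-2-methylpropan-1-ol
Product: 11 (R)-(3-bromo-2-methylpropoxy)triethylsilane
Conditions: TESCl, imidazole, CH2Cl2, 0 °C
Reagents that add atoms: chlorotriethylsilane (CC[Si](Cl)(CC)CC)
Why: Silylation of the primary alcohol gives an ether that survives halide exchange and zinc chemistry and can later be oxidised directly.

Step 6
Reactants: 11 (R)-(3-bromo-2-methylpropoxy)triethylsilane
Product: 12 (R)-triethyl(3-iodo-2-methylpropoxy)silane
Conditions: NaI, acetone, reflux
Reagents that add atoms: sodium iodide ([Na+].[I-])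
Why: Finkelstein exchange at the primary carbon leaves the future C10 stereocentre untouched.

Step 7
Reactants: 9 the aldehyde of step 4; 12 (R)-triethyl(3-iodo-2-methylpropoxy)silane
Product: 14 {3-[(1S,3S)-1-hydroxy-3-methyl-4-(triethylsilyloxy)butyl]-4-(tert-butyldimethylsilyloxymethyl)-5-oxofuran-2(5H)-ylidene}methyl 4-methylbenzenesulfonate (E/Z mixture), via dialkylzinc 13 (not isolated)
Conditions: 12 (2.5 equiv), Et2Zn, CuI (cat.), 50 °C, then vacuum; 9, Ti(OiPr)4, (1R,2R)-1,2-bis(trifluoromethanesulfonamido)cyclohexane (10 mol%), toluene, −20 °C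
Reagents that add atoms: none
Why: Iodine–zinc exchange gives the dialkylzinc, and the titanium–bis(sulfonamide)-catalysed alkyl addition to the aldehyde should set C8 as S under catalyst control while C10 is carried in from 10; lactone, enol tosylate and silyl ethers are inert to the organozinc.

Step 8
Reactants: 15 1-(tert-butyldimethylsilyloxy)propan-2-one; 16 triethyl phosphonoacetate
Product: 17 ethyl (E)-4-(tert-butyldimethylsilyloxy)-3-methylbut-2-enoate
Conditions: NaH, THF, 0 °C → rt
Reagents that add atoms: none
Why: Horner–Wadsworth–Emmons olefination of the α-silyloxy ketone should give mainly the E ester (ester anti to the larger CH2OTBS group), which is separated from the minor Z isomer.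

Step 9
Reactants: 17 ethyl (E)-4-(tert-butyldimethylsilyloxy)-3-methylbut-2-enoate
Product: 18 (E)-4-(tert-butyldimethylsilyloxy)-3-methylbut-2-enoic acid
Conditions: LiOH, THF/H2O, rt; 1 M HCl
Reagents that add atoms: lithium hydroxide ([Li+].[OH-])
Why: Saponification of the ethyl ester; the primary TBS ether and the alkene geometry are stable to aqueous LiOH at room temperature.

Step 10
Reactants: 14 the (8S,10S) alcohol of step 7; 18 (E)-4-(tert-butyldimethylsilyloxy)-3-methylbut-2-enoic acid
Product: 19 (8S,10S) C8 ester of 14 with the acyl group of 18 (C1 as CH2OTES; E/Z mixture)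
Conditions: DCC, DMAP (10 mol%), CH2Cl2, 0 °C
Reagents that add atoms: none
Why: Steglich esterification of the secondary allylic alcohol at 0 °C with little DMAP is chosen to avoid deconjugation of the β,β-disubstituted enoate and attack on the enol tosylate.

Step 11
Reactants: 19 the ester of step 10
Product: 20 (2S,4S)-4-[(E)-4-(tert-butyldimethylsilyloxy)-3-methylbut-2-enoyloxy]-2-methyl-4-[4-(tert-butyldimethylsilyloxymethyl)-5-oxo-2-(tosyloxymethylene)-2,5-dihydrofuran-3-yl]butanal (E/Z mixture)
Conditions: (COCl)2, DMSO, CH2Cl2, −78 → −40 °C; Et3N, −78 → 0 °C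
Reagents that add atoms: none
Why: Swern conditions cleave the primary triethylsilyl ether and oxidise it in situ to the aldehyde while the primary TBS ethers survive, and the low temperature protects the α-stereocentre C10.

Step 12
Reactants: 21 but-3-yn-2-ol (racemic)
Product: 22 (but-3-yn-2-yloxy)triethylsilane (racemic)
Conditions: TESCl, imidazole, CH2Cl2, 0 °C
Reagents that add atoms: chlorotriethylsilane (CC[Si](Cl)(CC)CC)
Why: Silylation of the secondary propargylic alcohol; the racemate is used because this carbon becomes the stereolabile C4.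

Step 13
Reactants: 20 the aldehyde of step 11; 22 (but-3-yn-2-yloxy)triethylsilane
Product: 25 propargylic alcohol in which the CHO of 20 has become CH(OH)–C≡C–CH(OTES)CH3 (epimers at C1 and C4; E/Z mixture), via lithium acetylide 23 (not isolated), via alkynyltitanium triisopropoxide 24 (not isolated)
Conditions: 22, n-BuLi, THF, −78 °C; ClTi(OiPr)3; 20, −78 → −30 °C
Reagents that add atoms: none
Why: The alkynyltitanium triisopropoxide should add to the aldehyde but not to the lactone, the esters or the enol tosylate and is too weakly basic to epimerise C10; the new carbinol configuration is irrelevant because it is oxidised in step 14.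

Step 14
Reactants: 25 the propargylic alcohol of step 13
Product: 26 ynone with C1 as ketone, C10–C(=O)–C≡C–CH(OTES)CH3 (C4 epimers; E/Z mixture)
Conditions: Dess–Martin periodinane, CH2Cl2, 0 °C → rt
Reagents that add atoms: none
Why: Dess–Martin oxidation of the propargylic alcohol under non-basic conditions should give the ynone without epimerising C10.

Step 15
Reactants: 26 the ynone of step 14
Product: 28 open-chain key precursor: 5-substituted 2-methylfuran-3(2H)-one tethered through (10S)-CH(CH3)–CH2–(8S)-CH(O-acyl) to the 5-(tosyloxymethylene)butenolide (both C4 epimers; E/Z mixture), via γ-hydroxy ynone 27 (not isolated)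
Conditions: PPTS, MeOH/CH2Cl2, 0 °C; (p-CF3C6H4)3PAuCl, AgOTf (5 mol%), toluene, rt
Reagents that add atoms: none
Why: Mild acidic methanolysis removes the secondary triethylsilyl ether selectively, and gold(I)-catalysed cycloisomerisation of a γ-hydroxy ynone is a known route to 3(2H)-furanones that needs neither base nor nucleophile, so the enol tosylate survives.

Step 16
Reactants: 28 the open-chain key precursor
Product: 31 13,4'-bis-O-TBS ether of the target (4S,8S,10S), via caesium furan-3-olate 29 (not isolated), via caesium dienolate adduct 30 (not isolated)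
Conditions: Cs2CO3 (2 equiv), MeCN, 2 mM (slow addition), 25–40 °C
Reagents that add atoms: none
Why: Proposed new method: caesium carbonate removes the acidic C4–H of the furanone to give the planar aromatic furan-3-olate 29, whose C4 adds to C5, the δ-carbon of the dienoate made up of the lactone carbonyl, C11=C7 and the enol tosylate C6=C5, to give the butenolide dienolate 30, which expels tosylate in an E1cB step and restores the C5=C6 bond. The closest known reactions are nucleophilic vinylic substitution (addition–elimination) of stabilised enolates on β-sulfonyloxy and β-halo enones, 1,6-addition–elimination of nucleophiles on 5-(halomethylene)furan-2(5H)-ones, and C2-alkylation of 3(2H)-furanone enolates; their combination in a ring closure of this size has not been shown. The nine-membered ring closes by C–C bond formation in a 9-endo-trig addition (C5=C6 lies inside the new ring, the enolate bond C3=C4 outside it), and the ring allows only the C5=C6 geometry with C4 syn to C7, so both enol tosylate isomers should give the same alkene. C4 is the only new stereocentre and is set under substrate control by C8: allylic 1,3-strain with the C11 CH2OTBS group holds H8 in the butenolide plane, which puts the C9–C10 tether and the furanolate on one face of the acceptor and the ester on the other, and a caesium-bridged synclinal Michael transition state with the enolate C3–O unit over the dienoate is expected to lead to 4S. The step needs C- over O-attack of the ambident furanolate (soft δ-carbon; C-attack gives the nine-membered ring, O-attack a ten-membered one), attack at C5 and not at the hindered tetrasubstituted C7, and ring closure over oligomerisation, which high dilution and slow addition should secure. C8 and C10 are not acidic towards carbonate and should stay as set, and tosylate is a far better leaving group than the C13 silanolate, so the dienolate 30 should not eliminate towards C13.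

Step 17
Reactants: 31 the bis-TBS ether of step 16
Product: 32 CNP0288314.1 (target)
Conditions: HF·pyridine, pyridine, THF, 0 °C → rt
Reagents that add atoms: none
Why: Buffered HF·pyridine should cleave both primary TBS ethers without touching the enol lactone, the vinylogous ester or the allylic ester.

Compound list
1 | but-2-yne-1,4-diol | OCC#CCO | starting material
2 | vinylmagnesium chloride | C=C[Mg]Cl | starting material
3 | chelated (Z)-alkenylmagnesium bis(chloromagnesium alkoxide) | C=C/C(CO[Mg]Cl)=C(/[Mg]Cl)CO[Mg]Cl | intermediate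
4 | (Z)-3-ethenyl-4-hydroxy-2-(hydroxymethyl)but-2-enoic acid | C=C/C(CO)=C(/C(=O)O)CO | intermediate
5 | 4-ethenyl-3-(hydroxymethyl)furan-2(5H)-one | O=C1OCC(C=C)=C1CO | intermediate
6 | 3-[(tert-butyldimethylsilyloxy)methyl]-4-ethenylfuran-2(5H)-one | O=C1OCC(C=C)=C1CO[Si](C)(C)C(C)(C)C | intermediate
7 | lithium [3-ethenyl-4-(tert-butyldimethylsilyloxymethyl)-5-oxofuran-2(5H)-ylidene]methanolate | [Li+].[O-]C=C1OC(=O)C(CO[Si](C)(C)C(C)(C)C)=C1C=C | intermediate
8 | [3-ethenyl-4-(tert-butyldimethylsilyloxymethyl)-5-oxofuran-2(5H)-ylidene]methyl 4-methylbenzenesulfonate (E/Z mixture) | Cc1ccc(cc1)S(=O)(=O)OC=C1OC(=O)C(CO[Si](C)(C)C(C)(C)C)=C1C=C | intermediate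
9 | [3-formyl-4-(tert-butyldimethylsilyloxymethyl)-5-oxofuran-2(5H)-ylidene]methyl 4-methylbenzenesulfonate (E/Z mixture) | Cc1ccc(cc1)S(=O)(=O)OC=C1OC(=O)C(CO[Si](C)(C)C(C)(C)C)=C1C=O | intermediate
10 | (R)-3-bromo-2-methylpropan-1-ol | BrC[C@H](C)CO | starting material
11 | (R)-(3-bromo-2-methylpropoxy)triethylsilane | BrC[C@H](C)CO[Si](CC)(CC)CC | intermediate
12 | (R)-triethyl(3-iodo-2-methylpropoxy)silane | IC[C@H](C)CO[Si](CC)(CC)CC | intermediate
13 | bis[(R)-2-methyl-3-(triethylsilyloxy)propyl]zinc | CC[Si](CC)(CC)OC[C@@H](C)C[Zn]C[C@H](C)CO[Si](CC)(CC)CC | intermediate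
14 | {3-[(1S,3S)-1-hydroxy-3-methyl-4-(triethylsilyloxy)butyl]-4-(tert-butyldimethylsilyloxymethyl)-5-oxofuran-2(5H)-ylidene}methyl 4-methylbenzenesulfonate (E/Z mixture) | O[C@H](C1=C(CO[Si](C)(C)C(C)(C)C)C(=O)OC1=COS(=O)(=O)c1ccc(C)cc1)C[C@H](C)CO[Si](CC)(CC)CC | intermediate
15 | 1-(tert-butyldimethylsilyloxy)propan-2-one | CC(=O)CO[Si](C)(C)C(C)(C)C | starting material
16 | triethyl phosphonoacetate | CCOC(=O)CP(=O)(OCC)OCC | starting material
17 | ethyl (E)-4-(tert-butyldimethylsilyloxy)-3-methylbut-2-enoate | CCOC(=O)/C=C(\C)CO[Si](C)(C)C(C)(C)C | intermediate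
18 | (E)-4-(tert-butyldimethylsilyloxy)-3-methylbut-2-enoic acid | OC(=O)/C=C(\C)CO[Si](C)(C)C(C)(C)C | intermediate
19 | (8S,10S) C8 (E)-4-(tert-butyldimethylsilyloxy)-3-methylbut-2-enoate of 14 (C1 as CH2OTES; E/Z mixture) | C/C(=C\C(=O)O[C@H](C1=C(CO[Si](C)(C)C(C)(C)C)C(=O)OC1=COS(=O)(=O)c1ccc(C)cc1)C[C@H](C)CO[Si](CC)(CC)CC)CO[Si](C)(C)C(C)(C)C | intermediate
20 | (2S,4S)-4-[(E)-4-(tert-butyldimethylsilyloxy)-3-methylbut-2-enoyloxy]-2-methyl-4-[4-(tert-butyldimethylsilyloxymethyl)-5-oxo-2-(tosyloxymethylene)-2,5-dihydrofuran-3-yl]butanal (E/Z mixture) | C/C(=C\C(=O)O[C@H](C1=C(CO[Si](C)(C)C(C)(C)C)C(=O)OC1=COS(=O)(=O)c1ccc(C)cc1)C[C@H](C)C=O)CO[Si](C)(C)C(C)(C)C | intermediate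
21 | but-3-yn-2-ol (racemic) | CC(O)C#C | starting material
22 | (but-3-yn-2-yloxy)triethylsilane (racemic) | CC(O[Si](CC)(CC)CC)C#C | intermediate
23 | lithium acetylide of 22 | [Li]C#CC(C)O[Si](CC)(CC)CC | intermediate
24 | [3-(triethylsilyloxy)but-1-ynyl]titanium triisopropoxide | CC(C)O[Ti](OC(C)C)(OC(C)C)C#CC(C)O[Si](CC)(CC)CC | intermediate
25 | propargylic alcohol: CHO of 20 replaced by CH(OH)–C≡C–CH(OTES)CH3 (epimers at C1 and C4; E/Z mixture) | C/C(=C\C(=O)O[C@H](C1=C(CO[Si](C)(C)C(C)(C)C)C(=O)OC1=COS(=O)(=O)c1ccc(C)cc1)C[C@H](C)C(O)C#CC(C)O[Si](CC)(CC)CC)CO[Si](C)(C)C(C)(C)C | intermediate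
26 | ynone: C1 ketone of 25 (C4 epimers; E/Z mixture) | C/C(=C\C(=O)O[C@H](C1=C(CO[Si](C)(C)C(C)(C)C)C(=O)OC1=COS(=O)(=O)c1ccc(C)cc1)C[C@H](C)C(=O)C#CC(C)O[Si](CC)(CC)CC)CO[Si](C)(C)C(C)(C)C | intermediate
27 | γ-hydroxy ynone: 26 without the triethylsilyl group | C/C(=C\C(=O)O[C@H](C1=C(CO[Si](C)(C)C(C)(C)C)C(=O)OC1=COS(=O)(=O)c1ccc(C)cc1)C[C@H](C)C(=O)C#CC(C)O)CO[Si](C)(C)C(C)(C)C | intermediate
28 | open-chain key precursor: 2-methylfuran-3(2H)-one linked at its C5 through (10S)-CH(CH3)–CH2–(8S)-CH(O-acyl) to the 5-(tosyloxymethylene)butenolide (C4 epimers; E/Z mixture) | C/C(=C\C(=O)O[C@H](C1=C(CO[Si](C)(C)C(C)(C)C)C(=O)OC1=COS(=O)(=O)c1ccc(C)cc1)C[C@H](C)C1=CC(=O)C(C)O1)CO[Si](C)(C)C(C)(C)C | intermediate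
29 | caesium 2-methylfuran-3-olate of 28 | C/C(=C\C(=O)O[C@H](C1=C(CO[Si](C)(C)C(C)(C)C)C(=O)OC1=COS(=O)(=O)c1ccc(C)cc1)C[C@H](C)c1cc([O-])c(C)o1)CO[Si](C)(C)C(C)(C)C.[Cs+] | intermediate
30 | caesium furan-2-olate adduct with the C4–C5 bond formed and C5 still bearing the tosyloxy group | C/C(=C\C(=O)O[C@H]1C[C@H](C)C2=CC(=O)[C@](C)(C(OS(=O)(=O)c3ccc(C)cc3)c3oc([O-])c(CO[Si](C)(C)C(C)(C)C)c31)O2)CO[Si](C)(C)C(C)(C)C.[Cs+] | intermediate
31 | 13,4'-bis-O-(tert-butyldimethylsilyl) ether of the target (4S,8S,10S) | C/C(=C\C(=O)O[C@H]1C[C@H](C)C2=CC(=O)[C@](C)(/C=C3/OC(=O)C(CO[Si](C)(C)C(C)(C)C)=C31)O2)CO[Si](C)(C)C(C)(C)C | intermediate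
32 | CNP0288314.1 | C/C(=C\C(=O)O[C@H]1C[C@H](C)C2=CC(=O)[C@](C)(/C=C3/OC(=O)C(CO)=C31)O2)CO | target

Total step count: 17. Longest linear sequence: 12 steps (steps 1, 2, 3, 4, 7, 10, 11, 13, 14, 15, 16, 17).

Steps most likely to fail

1. Step 16 (Proposed new method). The closure may fail through attack on the wrong face of the furanolate (C4 epimer), through oligomerisation, or through sulfonyl transfer to the furanolate oxygen. The fallback sets out from 28: O-silylation (TBSOTf, 2,6-lutidine, CH2Cl2, −78 °C) should give the 2-methyl-3-(tert-butyldimethylsilyloxy)furan F1, in which C4 is sp2. A palladium-catalysed intramolecular α-alkenylation of this silyl enol ether with its own enol tosylate (Pd2(dba)3, bulky biaryl phosphine, CsF, toluene, high dilution) would then form C4–C5 by reductive elimination and come back to the route at 31. This coupling is known for ketone enolates and silyl enol ethers with alkenyl sulfonates, and an enantiopure ligand can be used if the substrate bias is insufficient. Only the tosylate isomer with the sulfonyloxy group syn to C7 can close, so the other isomer would be equilibrated (catalytic iodine or light) or separated and recycled.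

2. Step 3. Formylation or sulfonylation may occur at the wrong site (lactone oxygen instead of the exocyclic oxygen), or the dienolate may lose silanolate from C13. The fallback sets out from 6: condensation with Bredereck's reagent (tert-butoxybis(dimethylamino)methane, toluene, 60 °C) under neutral conditions should give the 5-(dimethylaminomethylene)butenolide F2. Hydrolysis (1 M HCl, THF, 0 °C) should give the 5-(hydroxymethylene)butenolide F3, and sulfonylation (TsCl, 2,6-lutidine, CH2Cl2, 0 °C) comes back to the route at 8.

3. Step 7. The enantiofacial selectivity may be low, or transfer of the β-branched alkyl group slow. The fallback sets out from 9: addition of 13 without the chiral ligand (Ti(OiPr)4, toluene) should give the secondary alcohol F4 as a mixture of C8 epimers, and Dess–Martin oxidation the C8 ketone F5. Corey–Bakshi–Shibata reduction ((R)-2-methyl-CBS-oxazaborolidine, catecholborane, toluene, −78 °C), with the butenolide carbon as the large and the CH2 group as the small substituent, should set C8 as S and comes back to the route at 14.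

Further compounds
F1 | step 16 | 2-methyl-3-(tert-butyldimethylsilyloxy)furan derived from 28 (E/Z mixture at the enol tosylate) | C/C(=C\C(=O)O[C@H](C1=C(CO[Si](C)(C)C(C)(C)C)C(=O)OC1=COS(=O)(=O)c1ccc(C)cc1)C[C@H](C)c1cc(O[Si](C)(C)C(C)(C)C)c(C)o1)CO[Si](C)(C)C(C)(C)C
F2 | step 3 | 3-[(tert-butyldimethylsilyloxy)methyl]-5-(dimethylaminomethylene)-4-ethenylfuran-2(5H)-one | CN(C)C=C1OC(=O)C(CO[Si](C)(C)C(C)(C)C)=C1C=C
F3 | step 3 | 3-[(tert-butyldimethylsilyloxy)methyl]-4-ethenyl-5-(hydroxymethylene)furan-2(5H)-one | OC=C1OC(=O)C(CO[Si](C)(C)C(C)(C)C)=C1C=C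
F4 | step 7 | C8-epimeric mixture of alcohol 14 (10S; E/Z mixture) | OC(C1=C(CO[Si](C)(C)C(C)(C)C)C(=O)OC1=COS(=O)(=O)c1ccc(C)cc1)C[C@H](C)CO[Si](CC)(CC)CC
F5 | step 7 | C8 ketone: {3-[(3S)-3-methyl-4-(triethylsilyloxy)butanoyl]-4-(tert-butyldimethylsilyloxymethyl)-5-oxofuran-2(5H)-ylidene}methyl 4-methylbenzenesulfonate (E/Z mixture) | O=C(C1=C(CO[Si](C)(C)C(C)(C)C)C(=O)OC1=COS(=O)(=O)c1ccc(C)cc1)C[C@H](C)CO[Si](CC)(CC)CC
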